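**Retrosynthetic overview**
- The 3-OH is introduced last, by epoxidation of the C2=C3 bond of the corresponding flavone (tangeretin) and acid isomerisation of the epoxide.
- The pyranone ring, the only ring built, is closed by oxidative cyclisation (O1–C2 bond) of a 2'-hydroxychalcone.
- The chalcone comes from the key intermolecular Claisen–Schmidt aldol condensation of 2'-hydroxy-3',4',5',6'-tetramethoxyacetophenone with 4-methoxybenzaldehyde.
- The acetophenone comes from C-acetylation of 2,3,4,5-tetramethoxyphenol, made from 1,2,3,4-tetramethoxybenzene by formylation and Dakin oxidation.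
- 1,2,3,4-Tetramethoxybenzene comes from cheap 2,3,4-trimethoxybenzaldehyde by Dakin oxidation and O-methylation; both benzene rings are bought intact.

Assumption: the target has no stereocentre, so it is one achiral compound and needs no enantiocontrol; substrates and intermediates are numbered, auxiliary reagents are given by name and SMILES.

**Step 1**
Reactants: 1 2,3,4-trimethoxybenzaldehyde
Product: 3 2,3,4-trimethoxyphenol, via 2,3,4-trimethoxyphenyl formate 2 (not isolated)
Conditions: mCPBA (1.3 equiv), CH2Cl2, 0 °C → rt, 12 h; aq. NaHCO3/Na2SO3 wash; then K2CO3 (0.2 equiv), MeOH, rt, 1 h, N2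
Reagents that add atoms: mCPBA, OOC(=O)c1cccc(Cl)c1
Why: Baeyer–Villiger (Dakin-type) oxidation, in which the electron-rich o-methoxyaryl group migrates in preference to hydride to give formate 2, which base-catalysed methanolysis cleaves to the phenol; no stereocentre is formed.

**Step 2**
Reactants: 3 2,3,4-trimethoxyphenol
Product: 4 1,2,3,4-tetramethoxybenzene
Conditions: MeI (1.5 equiv), K2CO3 (2 equiv), acetone, reflux, 8 h
Reagents that add atoms: iodomethane, CI
Why: Williamson ether synthesis, a clean SN2 O-methylation of the phenoxide with no competing functionality.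

**Step 3**
Reactants: 4 1,2,3,4-tetramethoxybenzene
Product: 6 2,3,4,5-tetramethoxybenzaldehyde, via benzylidene-dimethyliminium chloride 5 (not isolated)
Conditions: POCl3 (2 equiv), DMF, 0 → 80 °C, 6 h; then ice/H2O, 50 °C, 30 min
Reagents that add atoms: N,N-dimethylformamide, CN(C)C=O; water, O
Why: Vilsmeier–Haack formylation, where the two free positions of symmetric 4 are equivalent so one regioisomer forms, and the iminium substituent deactivates the ring against a second substitution before hydrolysis to the aldehyde.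

**Step 4**
Reactants: 6 2,3,4,5-tetramethoxybenzaldehyde
Product: 8 2,3,4,5-tetramethoxyphenol, via 2,3,4,5-tetramethoxyphenyl formate 7 (not isolated)
Conditions: mCPBA (1.3 equiv), CH2Cl2, 0 °C → rt, 12 h; aq. NaHCO3/Na2SO3 wash; then K2CO3 (0.2 equiv), MeOH, rt, 1 h, N2 (use the air-sensitive phenol promptly)
Reagents that add atoms: mCPBA, OOC(=O)c1cccc(Cl)c1
Why: Baeyer–Villiger (Dakin-type) oxidation with aryl migration of the very electron-rich ring, followed by methanolysis of the labile aryl formate.

**Step 5**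
Reactants: 8 2,3,4,5-tetramethoxyphenol
Product: 10 1-(2-hydroxy-3,4,5,6-tetramethoxyphenyl)ethan-1-one, via difluoroboron chelate 9 (not isolated)
Conditions: AcOH (solvent), BF3·OEt2 (3 equiv), 90 °C, 3 h; then H2O/EtOH, 70 °C, 30 min
Reagents that add atoms: acetic acid, CC(=O)O
Why: BF3-mediated Friedel–Crafts (Nencki-type) C-acylation at the only unsubstituted ring position, ortho to the OH, with the product held as its O,O-BF2 chelate until aqueous hydrolysis, which prevents further reaction.

**Step 6**
Reactants: 10 1-(2-hydroxy-3,4,5,6-tetramethoxyphenyl)ethan-1-one; 11 4-methoxybenzaldehyde (1.2 equiv)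
Product: 13 (E)-1-(2-hydroxy-3,4,5,6-tetramethoxyphenyl)-3-(4-methoxyphenyl)prop-2-en-1-one (chalcone), via racemic aldol adduct 12 (not isolated)
Conditions: KOH (50% aq., 10 equiv), EtOH, rt, 48 h; then 2 M HCl to pH 3
Reagents that add atoms: none
Why: Claisen–Schmidt crossed aldol condensation, in which the enolate of the only enolisable partner 10 adds to non-enolisable 11 and aldol 12 dehydrates by E1cB to the thermodynamically favoured E-enone (its stereocentre is destroyed, water is the only co-product).

**Step 7**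
Reactants: 13 the chalcone
Product: 15 5,6,7,8-tetramethoxy-2-(4-methoxyphenyl)-4H-chromen-4-one (tangeretin), via racemic flavanone 14 (not isolated)
Conditions: I2 (10 mol%), DMSO, 120 °C, 2 h; aq. Na2S2O3 work-up
Reagents that add atoms: none
Why: Iodine-catalysed oxidative cyclisation, in which intramolecular oxa-Michael addition of the 2'-OH gives flavanone 14 and α-iodination/HI elimination gives the flavone while DMSO reoxidises HI to I2.

**Step 8**
Reactants: 15 tangeretin
Product: 17 3-hydroxy-5,6,7,8-tetramethoxy-2-(4-methoxyphenyl)-4H-chromen-4-one (target), via racemic flavone 2,3-epoxide 16 (not isolated)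
Conditions: DMDO (ca. 0.07 M in acetone, freshly made from Oxone/NaHCO3/acetone, 4 equiv in portions), CH2Cl2, 0 °C → rt, dark, 48 h; evaporate; then p-TsOH·H2O (10 mol%), CH2Cl2, rt, 1 h
Reagents that add atoms: dimethyldioxirane, CC1(C)OO1
Why: Neutral DMDO epoxidation of the C2=C3 bond gives labile epoxide 16, which under acid catalysis opens at C2 to the aryl- and oxygen-stabilised cation and loses H-3 to give the aromatic 3-hydroxypyranone, removing both stereocentres of 16.

**Compound list**
1 | 2,3,4-trimethoxybenzaldehyde | COc1ccc(C=O)c(OC)c1OC | starting material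
2 | 2,3,4-trimethoxyphenyl formate | COc1ccc(OC=O)c(OC)c1OC | intermediate
3 | 2,3,4-trimethoxyphenol | COc1ccc(O)c(OC)c1OC | intermediate
4 | 1,2,3,4-tetramethoxybenzene | COc1ccc(OC)c(OC)c1OC | intermediate
5 | N,N-dimethyl-(2,3,4,5-tetramethoxybenzylidene)iminium chloride | C[N+](C)=Cc1cc(OC)c(OC)c(OC)c1OC.[Cl-] | intermediate
6 | 2,3,4,5-tetramethoxybenzaldehyde | COc1cc(C=O)c(OC)c(OC)c1OC | intermediate
7 | 2,3,4,5-tetramethoxyphenyl formate | COc1cc(OC=O)c(OC)c(OC)c1OC | intermediate
8 | 2,3,4,5-tetramethoxyphenol | COc1cc(O)c(OC)c(OC)c1OC | intermediate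
9 | O,O-difluoroboron chelate of 2-acetyl-3,4,5,6-tetramethoxyphenol | CC1=[O+][B-](F)(F)Oc2c1c(OC)c(OC)c(OC)c2OC | intermediate
10 | 1-(2-hydroxy-3,4,5,6-tetramethoxyphenyl)ethan-1-one | CC(=O)c1c(O)c(OC)c(OC)c(OC)c1OC | intermediate
11 | 4-methoxybenzaldehyde | COc1ccc(C=O)cc1 | starting material
12 | racemic 3-hydroxy-1-(2-hydroxy-3,4,5,6-tetramethoxyphenyl)-3-(4-methoxyphenyl)propan-1-one | COc1ccc(C(O)CC(=O)c2c(O)c(OC)c(OC)c(OC)c2OC)cc1 | intermediate
13 | (E)-1-(2-hydroxy-3,4,5,6-tetramethoxyphenyl)-3-(4-methoxyphenyl)prop-2-en-1-one | COc1ccc(/C=C/C(=O)c2c(O)c(OC)c(OC)c(OC)c2OC)cc1 | intermediate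
14 | racemic 5,6,7,8-tetramethoxy-2-(4-methoxyphenyl)chroman-4-one | COc1ccc(C2CC(=O)c3c(OC)c(OC)c(OC)c(OC)c3O2)cc1 | intermediate
15 | 5,6,7,8-tetramethoxy-2-(4-methoxyphenyl)-4H-chromen-4-one (tangeretin) | COc1ccc(-c2cc(=O)c3c(OC)c(OC)c(OC)c(OC)c3o2)cc1 | intermediate
16 | racemic 2,3-epoxy-5,6,7,8-tetramethoxy-2-(4-methoxyphenyl)chroman-4-one (cis-fused epoxide) | COc1ccc(C23OC2C(=O)c2c(OC)c(OC)c(OC)c(OC)c2O3)cc1 | intermediate
17 | 3-hydroxy-5,6,7,8-tetramethoxy-2-(4-methoxyphenyl)-4H-chromen-4-one | COc1ccc(-c2oc3c(OC)c(OC)c(OC)c(OC)c3c(=O)c2O)cc1 | target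

**Totals**
Total steps: 8. Longest linear sequence: 8 steps (1 → 17); 11 enters as a purchased fragment in step 6.

**Three steps most likely to fail**

Step 8. The C2=C3 bond is part of a vinylogous ester and is epoxidised only slowly, so the very electron-rich tetramethoxy ring may be over-oxidised by excess DMDO. The fallback sets out from 15 and returns at 17: treat 15 with LDA (THF, −78 °C) in the presence of B(OMe)3, so that the C-3 anion is trapped as dimethyl [5,6,7,8-tetramethoxy-2-(4-methoxyphenyl)-4-oxo-4H-chromen-3-yl]boronate F4, then oxidise in the same pot with H2O2/AcOH (0 °C → rt) to give 17.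

Step 5. The acylation site is flanked by OH and OMe on an oxidation-prone phenol, so the reaction may stop at the O-acetate or suffer partial demethylation. The fallback sets out from 8 and returns at 10: O-methylate 8 (MeI, K2CO3, acetone) to pentamethoxybenzene F1, acetylate its single free position (AcCl, AlCl3, CH2Cl2, 0 °C) to 1-(2,3,4,5,6-pentamethoxyphenyl)ethan-1-one F2, then cleave one of the two equivalent carbonyl-flanking methyl ethers through the boron chelate with BCl3 (1.1 equiv, CH2Cl2, −78 → 0 °C) to give 10.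

Step 7. HI formed in situ can cleave the chelated 5-OMe group, or the reaction can stall at flavanone 14. The fallback sets out from 10 and returns at 15, replacing the chalcone by a diketone: deprotonate 10 with LiHMDS (3.2 equiv, THF, −78 °C) and C-acylate the dianion with 4-methoxybenzoyl chloride (intermolecular Claisen condensation) to give 1-(2-hydroxy-3,4,5,6-tetramethoxyphenyl)-3-(4-methoxyphenyl)propane-1,3-dione F3, then cyclodehydrate (cat. H2SO4, AcOH, 95 °C) to give 15.

**Further compounds**
F1 | step 5 | pentamethoxybenzene | COc1cc(OC)c(OC)c(OC)c1OC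
F2 | step 5 | 1-(2,3,4,5,6-pentamethoxyphenyl)ethan-1-one | CC(=O)c1c(OC)c(OC)c(OC)c(OC)c1OC
F3 | step 7 | 1-(2-hydroxy-3,4,5,6-tetramethoxyphenyl)-3-(4-methoxyphenyl)propane-1,3-dione | COc1ccc(C(=O)CC(=O)c2c(O)c(OC)c(OC)c(OC)c2OC)cc1
F4 | step 8 | dimethyl [5,6,7,8-tetramethoxy-2-(4-methoxyphenyl)-4-oxo-4H-chromen-3-yl]boronate | COB(OC)c1c(-c2ccc(OC)cc2)oc2c(OC)c(OC)c(OC)c(OC)c2c1=O
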